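**Plan**
Locants: ring C1 (C=O), C2 (oxirane C–CH3), C3 (oxirane CH), C4 (CH2), C5 (CH bearing the side chain), C6 (CH–O-angeloyl); side chain C7 (=CH2), C8 (CH–O-angeloyl), then the prenyl unit.
Cuts: the C6 angelate (last step); then C1–C2 together with the C3–O oxirane bond in one event, back to an open-chain α-silyloxy aldehyde / α-chloro methyl ketone; then C5–C6 (anti-aldol) and C7=CH2 (methylenation), back to an α′-angeloyloxy ketone made from methyl (S)-glycidate.
Forward: C8 unit from the glycidate, ketone by Weinreb/Grignard chemistry, aldol joins C5–C6, methylenation at C7, chlorination at C3, then ring A (the cyclohexanone) and the oxirane ring close in one operation, C6 angelate last.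
Enabling feature: O=C1–C2(O)(CH3)–C3(O) is an acyloin whose tertiary oxygen also bridges to C3, so an aldehyde carbon C1 (as acyl anion) can add to a C2 methyl ketone and the alkoxide formed can displace an anti leaving group on C3.
Stereochemistry: C8 from the chiral pool; C5 and C6 from C8 by 1,4-induction in the boron anti-aldol; C3 by catalyst-controlled α-chlorination followed by SN2 inversion; C2 by the chair/Cornforth transition state of the ring closure.

Key step: step 12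

Assumption: in step 9 the (2S,5S) antipode of 2,5-diphenylpyrrolidine is taken as the one that delivers the (R)-α-chloro aldehyde (chlorination on the enamine face away from the neighbouring phenyl group). TBS = tert-butyldimethylsilyl.

**Step 1**
Reactants: 1 methyl (2S)-oxirane-2-carboxylate
Product: 2 methyl (2S)-2-hydroxy-5-methylhex-4-enoate
Conditions: 2-methylprop-1-enylmagnesium bromide, CuBr·SMe2 (10 mol%), THF, −40 → −20 °C
Reagents that add atoms: 2-methylprop-1-enylmagnesium bromide, CC(C)=C[Mg]Br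
Why: Copper-catalysed Grignard opening of a terminal epoxide (SN2 at the CH2 carbon) should leave the glycidate stereocentre untouched and give the (S)-α-hydroxy ester that becomes C8.

**Step 2**
Reactants: 2 methyl (2S)-2-hydroxy-5-methylhex-4-enoate
Product: 3 (2S)-2-hydroxy-N-methoxy-N,5-dimethylhex-4-enamide
Conditions: MeNH(OMe)·HCl, i-PrMgCl, THF, −20 → 0 °C
Reagents that add atoms: N,O-dimethylhydroxylamine hydrochloride, CNOC.Cl
Why: Weinreb amide formation from an α-hydroxy ester with the chloromagnesium amide of MeNH(OMe), as established for lactate esters, breaks no bond at the stereocentre.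

**Step 3**
Reactants: 3 (2S)-2-hydroxy-N-methoxy-N,5-dimethylhex-4-enamide; 4 4-chloro-1,1-dimethoxybutane
Product: 6 (6S)-6-hydroxy-1,1-dimethoxy-9-methyldec-8-en-5-one, via Grignard reagent 5 (not isolated)
Conditions: 4, Mg, THF, reflux; then 3, THF, 0 → 23 °C (3 equiv of 5); aq. NH4Cl
Reagents that add atoms: none
Why: Weinreb ketone synthesis: the Grignard reagent adds once to the N-methoxy-N-methyl amide through the stable magnesium chelate, the excess reagent covering the free hydroxyl.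

**Step 4**
Reactants: 6 (6S)-6-hydroxy-1,1-dimethoxy-9-methyldec-8-en-5-one
Product: 7 (6S)-1,1-dimethoxy-9-methyl-5-oxodec-8-en-6-yl (2Z)-2-methylbut-2-enoate
Conditions: (2Z)-2-methylbut-2-enoic acid, 2,4,6-trichlorobenzoyl chloride, Et3N, toluene, 23 °C; then 6, 23 → 50 °C
Reagents that add atoms: (2Z)-2-methylbut-2-enoic acid (angelic acid), C/C=C(/C)C(=O)O
Why: Yamaguchi esterification through the mixed 2,4,6-trichlorobenzoic anhydride without a nucleophilic catalyst should acylate the secondary α-hydroxy ketone with retention of the Z (angelate) geometry.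

**Step 5**
Reactants: 7 (6S)-1,1-dimethoxy-9-methyl-5-oxodec-8-en-6-yl (2Z)-2-methylbut-2-enoate; 8 2-[(tert-butyldimethylsilyl)oxy]acetaldehyde
Product: 11 (2S,3R,5S)-1-[(TBS)oxy]-3-(3,3-dimethoxypropyl)-2-hydroxy-8-methyl-4-oxonon-7-en-5-yl (2Z)-2-methylbut-2-enoate, via boron enolate 9 (not isolated), via boron aldolate 10 (not isolated)
Conditions: (c-C6H11)2BCl, Me2NEt, Et2O, −78 → 0 °C; 8, −78 → −20 °C; MeOH, pH 7 buffer, 30% H2O2, 0 °C
Reagents that add atoms: none
Why: Boron-mediated anti-aldol reaction of an α′-acyloxy ketone: (c-C6H11)2BCl/Me2NEt gives the (E)-enol borinate, and the Zimmerman–Traxler chair with C8–H eclipsing the enolate (A(1,3) strain) and the acyloxy group turned toward the aldehyde should set C5 and C6 (anti) from C8.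

**Step 6**
Reactants: 11 (the aldol adduct)
Product: 12 (2S,3R,5S)-1,2-bis[(TBS)oxy]-3-(3,3-dimethoxypropyl)-8-methyl-4-oxonon-7-en-5-yl (2Z)-2-methylbut-2-enoate
Conditions: TBSOTf, 2,6-lutidine, CH2Cl2, −78 °C
Reagents that add atoms: tert-butyldimethylsilyl trifluoromethanesulfonate, CC(C)(C)[Si](C)(C)OS(=O)(=O)C(F)(F)F
Why: Silyl ether formation with the silyl triflate at −78 °C should protect the hindered secondary hydroxyl faster than the triflate can activate the acetal.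

**Step 7**
Reactants: 12 (the bis-silyl ether ketone)
Product: 13 (2S,3S,5S)-1,2-bis[(TBS)oxy]-3-(3,3-dimethoxypropyl)-8-methyl-4-methylidenenon-7-en-5-yl (2Z)-2-methylbut-2-enoate
Conditions: Cp2Ti(μ-CH2)(μ-Cl)AlMe2, pyridine, THF/toluene, −40 → 0 °C
Reagents that add atoms: Cp2Ti(μ-CH2)(μ-Cl)AlMe2 (Tebbe reagent), C[Al-]1(C)C[Ti](C2C=CC=C2)(C2C=CC=C2)[Cl+]1
Why: Tebbe methylenation (titanium methylidene, via an oxatitanacyclobutane) is non-basic and should convert the hindered, enolisable ketone without epimerising C5 or C8 and, at low temperature, without touching the conjugated ester.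

**Step 8**
Reactants: 13 (the methylidene acetal)
Product: 14 (2S,3S,5S)-1,2-bis[(TBS)oxy]-8-methyl-4-methylidene-3-(3-oxopropyl)non-7-en-5-yl (2Z)-2-methylbut-2-enoate
Conditions: pyridinium p-toluenesulfonate (10 mol%), acetone/H2O, 23 °C
Reagents that add atoms: water, O
Why: Acid-catalysed acetal hydrolysis with pyridinium p-toluenesulfonate should free the unhindered aldehyde and spare both silyl ethers.

**Step 9**
Reactants: 14 (the aldehyde)
Product: 16 (2S,3S,5S)-1,2-bis[(TBS)oxy]-3-[(2R)-2-chloro-3-hydroxybutyl]-8-methyl-4-methylidenenon-7-en-5-yl (2Z)-2-methylbut-2-enoate (carbinol epimers), via chloro aldehyde 15 (not isolated)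
Conditions: N-chlorosuccinimide, (2S,5S)-2,5-diphenylpyrrolidine (10 mol%), CH2Cl2, 0 → 23 °C; pentane, filter, concentrate cold; MeMgBr, Et2O, −78 °C
Reagents that add atoms: N-chlorosuccinimide, ClN1C(=O)CCC1=O; methylmagnesium bromide, C[Mg]Br
Why: Enamine-catalysed α-chlorination of an aldehyde with the C2-symmetric amine should set the (R)-chloride at C3 under catalyst control, and the Grignard addition to the highly electrophilic α-chloro aldehyde at −78 °C should spare the ester; the new carbinol centre is removed in step 11.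

**Step 10**
Reactants: 16 (the chlorohydrin)
Product: 17 (2S,3S,5S)-2-[(TBS)oxy]-3-[(2R)-2-chloro-3-hydroxybutyl]-1-hydroxy-8-methyl-4-methylidenenon-7-en-5-yl (2Z)-2-methylbut-2-enoate (carbinol epimers)
Conditions: HF·pyridine, pyridine, THF, 0 °C
Reagents that add atoms: none
Why: Selective desilylation: buffered HF·pyridine should cleave the primary silyl ether much faster than the hindered secondary one.

**Step 11**
Reactants: 17 (the diol)
Product: 18 (2S,3S,5S)-2-[(TBS)oxy]-3-[(2R)-2-chloro-3-oxobutyl]-8-methyl-4-methylidene-1-oxonon-7-en-5-yl (2Z)-2-methylbut-2-enoate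
Conditions: Dess–Martin periodinane (1,1,1-triacetoxy-1,1-dihydro-1,2-benziodoxol-3(1H)-one, 2.5 equiv), CH2Cl2, 0 → 23 °C; used directly
Reagents that add atoms: none
Why: Dess–Martin oxidation should convert the primary alcohol to the aldehyde and the chlorohydrin to the α-chloro ketone under non-basic conditions that preserve C3 and C6.

**Step 12**
Reactants: 18 (the α-silyloxy aldehyde / α-chloro methyl ketone)
Product: 20 (3S)-2-[(1S,3S,4S,6S)-3-[(TBS)oxy]-1-methyl-2-oxo-7-oxabicyclo[4.1.0]heptan-4-yl]-6-methylhepta-1,5-dien-3-yl (2Z)-2-methylbut-2-enoate, via chlorohydrin ketol 19 (not isolated)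
Conditions: 2-(pentafluorophenyl)-6,7-dihydro-5H-pyrrolo[2,1-c][1,2,4]triazol-2-ium tetrafluoroborate (20 mol%), i-Pr2NEt (2 equiv), toluene (0.02 M), 23 °C
Reagents that add atoms: none
Why: Proposed new method: the triazolylidene adds to the C1 aldehyde to give the Breslow intermediate, whose nucleophilic C1 attacks the C2 methyl ketone (6-exo-trig, crossed aldehyde–ketone benzoin), and the tertiary alkoxide then displaces the anti-periplanar C3 chloride (3-exo-tet, halohydrin closure as in the second stage of a Darzens reaction) before or after the carbene leaves C1, so the cyclohexanone and the oxirane arise in one operation. The closest known reactions are the carbene-catalysed intramolecular aldehyde–ketone benzoin cyclisation of 6-oxoheptanals to 2-hydroxy-2-methylcyclohexanones and the base closure of trans-halohydrins; an α-chloro ketone has not been shown as the benzoin acceptor. C2 is set in a chair transition state with the C5 dienyl and C6 silyloxy groups equatorial, the C3–Cl bond axial and the ketone oxygen axial and anti to it (Cornforth dipole alignment, methyl equatorial), which is also the only adduct able to close; C3 is set by SN2 inversion of the (R)-chloride from step 9. The step needs carbonyl addition to win over substitution at C3 by the carbene or the Breslow carbon and over a Darzens-type aldol of the chloro ketone enolate, and it needs C3 and C6 not to epimerise; the hindered, weakly basic pentafluorophenyl carbene, the amine base, high dilution and the reversibility of the benzoin addition (a syn, non-closing adduct can revert) should secure this.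

**Step 13**
Reactants: 20 (the silylated epoxy ketone)
Product: 21 (3S)-2-[(1S,3S,4S,6S)-3-hydroxy-1-methyl-2-oxo-7-oxabicyclo[4.1.0]heptan-4-yl]-6-methylhepta-1,5-dien-3-yl (2Z)-2-methylbut-2-enoate
Conditions: HF·pyridine, pyridine, THF, 0 → 23 °C
Reagents that add atoms: none
Why: Fluoride-mediated desilylation in buffered medium should free the C6 hydroxyl without opening the oxirane or cleaving the angelate.

**Step 14**
Reactants: 21 (the hydroxy epoxy ketone)
Product: 22 (1S,3S,4S,6S)-1-methyl-4-[(3S)-6-methyl-3-{[(2Z)-2-methylbut-2-enoyl]oxy}hepta-1,5-dien-2-yl]-2-oxo-7-oxabicyclo[4.1.0]heptan-3-yl (2Z)-2-methylbut-2-enoate (target)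
Conditions: (2Z)-2-methylbut-2-enoic acid, 2,4,6-trichlorobenzoyl chloride, Et3N, toluene, 23 °C; then 21, 23 → 70 °C
Reagents that add atoms: (2Z)-2-methylbut-2-enoic acid (angelic acid), C/C=C(/C)C(=O)O
Why: Yamaguchi esterification with the preformed mixed anhydride and no nucleophilic catalyst should give the second angelate with retention of the Z geometry and without touching any stereocentre.

**Compound list**
1 | methyl (2S)-oxirane-2-carboxylate (methyl (S)-glycidate) | COC(=O)[C@@H]1CO1 | starting material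
2 | methyl (2S)-2-hydroxy-5-methylhex-4-enoate | COC(=O)[C@@H](O)CC=C(C)C | intermediate
3 | (2S)-2-hydroxy-N-methoxy-N,5-dimethylhex-4-enamide | CON(C)C(=O)[C@@H](O)CC=C(C)C | intermediate
4 | 4-chloro-1,1-dimethoxybutane | COC(OC)CCCCl | starting material
5 | (4,4-dimethoxybutyl)magnesium chloride | COC(OC)CCC[Mg]Cl | intermediate
6 | (6S)-6-hydroxy-1,1-dimethoxy-9-methyldec-8-en-5-one | COC(OC)CCCC(=O)[C@@H](O)CC=C(C)C | intermediate
7 | (6S)-1,1-dimethoxy-9-methyl-5-oxodec-8-en-6-yl (2Z)-2-methylbut-2-enoate | COC(OC)CCCC(=O)[C@@H](OC(=O)/C(C)=C\C)CC=C(C)C | intermediate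
8 | 2-[(tert-butyldimethylsilyl)oxy]acetaldehyde | CC(C)(C)[Si](C)(C)OCC=O | starting material
9 | (4E,6S)-5-[(dicyclohexylboranyl)oxy]-1,1-dimethoxy-9-methyldeca-4,8-dien-6-yl (2Z)-2-methylbut-2-enoate | COC(OC)CC/C=C(/OB(C1CCCCC1)C1CCCCC1)[C@@H](OC(=O)/C(C)=C\C)CC=C(C)C | intermediate
10 | (2S,3R,5S)-1-[(TBS)oxy]-2-[(dicyclohexylboranyl)oxy]-3-(3,3-dimethoxypropyl)-8-methyl-4-oxonon-7-en-5-yl (2Z)-2-methylbut-2-enoate | CC(C)=CC[C@H](OC(=O)/C(C)=C\C)C(=O)[C@H](CCC(OC)OC)[C@H](OB(C1CCCCC1)C1CCCCC1)CO[Si](C)(C)C(C)(C)C | intermediate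
11 | (2S,3R,5S)-1-[(TBS)oxy]-3-(3,3-dimethoxypropyl)-2-hydroxy-8-methyl-4-oxonon-7-en-5-yl (2Z)-2-methylbut-2-enoate | CC(C)=CC[C@H](OC(=O)/C(C)=C\C)C(=O)[C@H](CCC(OC)OC)[C@H](O)CO[Si](C)(C)C(C)(C)C | intermediate
12 | (2S,3R,5S)-1,2-bis[(TBS)oxy]-3-(3,3-dimethoxypropyl)-8-methyl-4-oxonon-7-en-5-yl (2Z)-2-methylbut-2-enoate | CC(C)=CC[C@H](OC(=O)/C(C)=C\C)C(=O)[C@H](CCC(OC)OC)[C@H](O[Si](C)(C)C(C)(C)C)CO[Si](C)(C)C(C)(C)C | intermediate
13 | (2S,3S,5S)-1,2-bis[(TBS)oxy]-3-(3,3-dimethoxypropyl)-8-methyl-4-methylidenenon-7-en-5-yl (2Z)-2-methylbut-2-enoate | CC(C)=CC[C@H](OC(=O)/C(C)=C\C)C(=C)[C@H](CCC(OC)OC)[C@H](O[Si](C)(C)C(C)(C)C)CO[Si](C)(C)C(C)(C)C | intermediate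
14 | (2S,3S,5S)-1,2-bis[(TBS)oxy]-8-methyl-4-methylidene-3-(3-oxopropyl)non-7-en-5-yl (2Z)-2-methylbut-2-enoate | CC(C)=CC[C@H](OC(=O)/C(C)=C\C)C(=C)[C@H](CCC=O)[C@H](O[Si](C)(C)C(C)(C)C)CO[Si](C)(C)C(C)(C)C | intermediate
15 | (2S,3S,5S)-1,2-bis[(TBS)oxy]-3-[(2R)-2-chloro-3-oxopropyl]-8-methyl-4-methylidenenon-7-en-5-yl (2Z)-2-methylbut-2-enoate | CC(C)=CC[C@H](OC(=O)/C(C)=C\C)C(=C)[C@H](C[C@@H](Cl)C=O)[C@H](O[Si](C)(C)C(C)(C)C)CO[Si](C)(C)C(C)(C)C | intermediate
16 | (2S,3S,5S)-1,2-bis[(TBS)oxy]-3-[(2R)-2-chloro-3-hydroxybutyl]-8-methyl-4-methylidenenon-7-en-5-yl (2Z)-2-methylbut-2-enoate (carbinol epimers) | CC(C)=CC[C@H](OC(=O)/C(C)=C\C)C(=C)[C@H](C[C@@H](Cl)C(C)O)[C@H](O[Si](C)(C)C(C)(C)C)CO[Si](C)(C)C(C)(C)C | intermediate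
17 | (2S,3S,5S)-2-[(TBS)oxy]-3-[(2R)-2-chloro-3-hydroxybutyl]-1-hydroxy-8-methyl-4-methylidenenon-7-en-5-yl (2Z)-2-methylbut-2-enoate (carbinol epimers) | CC(C)=CC[C@H](OC(=O)/C(C)=C\C)C(=C)[C@H](C[C@@H](Cl)C(C)O)[C@H](O[Si](C)(C)C(C)(C)C)CO | intermediate
18 | (2S,3S,5S)-2-[(TBS)oxy]-3-[(2R)-2-chloro-3-oxobutyl]-8-methyl-4-methylidene-1-oxonon-7-en-5-yl (2Z)-2-methylbut-2-enoate | CC(C)=CC[C@H](OC(=O)/C(C)=C\C)C(=C)[C@H](C[C@@H](Cl)C(C)=O)[C@H](O[Si](C)(C)C(C)(C)C)C=O | intermediate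
19 | (3S)-2-[(1S,2S,4R,5R)-2-[(TBS)oxy]-5-chloro-4-hydroxy-4-methyl-3-oxocyclohexyl]-6-methylhepta-1,5-dien-3-yl (2Z)-2-methylbut-2-enoate | C=C([C@H](CC=C(C)C)OC(=O)/C(C)=C\C)[C@@H]1C[C@@H](Cl)[C@](C)(O)C(=O)[C@H]1O[Si](C)(C)C(C)(C)C | intermediate
20 | (3S)-2-[(1S,3S,4S,6S)-3-[(TBS)oxy]-1-methyl-2-oxo-7-oxabicyclo[4.1.0]heptan-4-yl]-6-methylhepta-1,5-dien-3-yl (2Z)-2-methylbut-2-enoate | C=C([C@H](CC=C(C)C)OC(=O)/C(C)=C\C)[C@@H]1C[C@@H]2O[C@]2(C)C(=O)[C@H]1O[Si](C)(C)C(C)(C)C | intermediate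
21 | (3S)-2-[(1S,3S,4S,6S)-3-hydroxy-1-methyl-2-oxo-7-oxabicyclo[4.1.0]heptan-4-yl]-6-methylhepta-1,5-dien-3-yl (2Z)-2-methylbut-2-enoate | C=C([C@H](CC=C(C)C)OC(=O)/C(C)=C\C)[C@@H]1C[C@@H]2O[C@]2(C)C(=O)[C@H]1O | intermediate
22 | (1S,3S,4S,6S)-1-methyl-4-[(3S)-6-methyl-3-{[(2Z)-2-methylbut-2-enoyl]oxy}hepta-1,5-dien-2-yl]-2-oxo-7-oxabicyclo[4.1.0]heptan-3-yl (2Z)-2-methylbut-2-enoate | C=C([C@H](CC=C(C)C)OC(=O)/C(C)=C\C)[C@@H]1C[C@@H]2O[C@]2(C)C(=O)[C@H]1OC(=O)/C(C)=C\C | target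

**Step count and risks**
Total: 14 steps. Longest linear sequence: 14 steps (1 → 22).

Step 12 (proposed new method). What may go wrong: substitution at C3 by the carbene or the Breslow carbon instead of carbonyl addition, a Darzens-type aldol of the chloro ketone enolate, base-mediated epimerisation at C3 or C6 before closure, or slow formation of the Breslow intermediate at the hindered aldehyde. The fallback uses known chemistry only, sets out from 14 and comes back at 20. MeMgBr (Et2O, −78 °C) should give the secondary alcohol (2S,3S,5S)-1,2-bis[(TBS)oxy]-3-(3-hydroxybutyl)-8-methyl-4-methylidenenon-7-en-5-yl angelate F1. Buffered HF·pyridine frees the primary hydroxyl to give the diol F2, and Dess–Martin oxidation gives the chlorine-free keto aldehyde F3. The precedented carbene-catalysed aldehyde–ketone benzoin cyclisation (same triazolium tetrafluoroborate, 1,8-diazabicyclo[5.4.0]undec-7-ene, THF/t-BuOH) closes the same C1–C2 bond to the tertiary ketol F4. SOCl2/pyridine dehydrates it by anti-elimination through the axial C3–H to the 2-methylcyclohex-2-enone F5. Luche reduction (NaBH4, CeCl3·7H2O, MeOH) should give the equatorial allylic alcohol F6, and VO(acac)2/t-BuOOH epoxidises syn to that hydroxyl to give the epoxy alcohol F7. Dess–Martin oxidation returns to 20.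

Step 5. What may go wrong: weaker π-facial control if the angeloyloxy group directs less well than the benzoyloxy group for which this aldol is established, or interference of the chloroborane with the acetal. The fallback sets out from 6 and comes back at 13. Benzoic anhydride, 4-(dimethylamino)pyridine and i-Pr2NEt give the benzoate (6S)-1,1-dimethoxy-9-methyl-5-oxodec-8-en-6-yl benzoate F8. The same enolisation and aldol with 8 give the anti-aldol adduct F9, TBSOTf/2,6-lutidine gives the bis-silyl ether F10, and Cp2Ti(μ-CH2)(μ-Cl)AlMe2 gives the methylidene benzoate F11. i-Bu2AlH (CH2Cl2, −78 °C) removes the benzoate to give the allylic alcohol F12, and the esterification of step 4 with angelic acid returns to 13.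

Step 14. What may go wrong: Z → E isomerisation of the acyl unit to the tiglate during acyl transfer, and base- or heat-induced enolisation, α-ketol shift or oxirane opening of the hydroxy epoxy ketone. The fallback sets out from 21 and comes back at 22. Esterification with 2-[bis(2,2,2-trifluoroethoxy)phosphoryl]propanoic acid (N,N′-dicyclohexylcarbodiimide, 4-(dimethylamino)pyridine 5 mol%, CH2Cl2, 0 °C) gives the phosphonate ester (1S,3S,4S,6S)-1-methyl-4-[(3S)-6-methyl-3-{[(2Z)-2-methylbut-2-enoyl]oxy}hepta-1,5-dien-2-yl]-2-oxo-7-oxabicyclo[4.1.0]heptan-3-yl 2-[bis(2,2,2-trifluoroethoxy)phosphoryl]propanoate F13. Still–Gennari olefination (KN(SiMe3)2, 18-crown-6, THF, −78 °C, acetaldehyde) then builds the Z-configured 2-methylbut-2-enoate on the ester and gives 22.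

**Further compounds**
F1 | step 12 | (2S,3S,5S)-1,2-bis[(TBS)oxy]-3-(3-hydroxybutyl)-8-methyl-4-methylidenenon-7-en-5-yl (2Z)-2-methylbut-2-enoate (carbinol epimers) | CC(C)=CC[C@H](OC(=O)/C(C)=C\C)C(=C)[C@H](CCC(C)O)[C@H](O[Si](C)(C)C(C)(C)C)CO[Si](C)(C)C(C)(C)C
F2 | step 12 | (2S,3S,5S)-2-[(TBS)oxy]-1-hydroxy-3-(3-hydroxybutyl)-8-methyl-4-methylidenenon-7-en-5-yl (2Z)-2-methylbut-2-enoate (carbinol epimers) | CC(C)=CC[C@H](OC(=O)/C(C)=C\C)C(=C)[C@H](CCC(C)O)[C@H](O[Si](C)(C)C(C)(C)C)CO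
F3 | step 12 | (2S,3S,5S)-2-[(TBS)oxy]-8-methyl-4-methylidene-1-oxo-3-(3-oxobutyl)non-7-en-5-yl (2Z)-2-methylbut-2-enoate | CC(C)=CC[C@H](OC(=O)/C(C)=C\C)C(=C)[C@H](CCC(C)=O)[C@H](O[Si](C)(C)C(C)(C)C)C=O
F4 | step 12 | (3S)-2-[(1S,2S,4S)-2-[(TBS)oxy]-4-hydroxy-4-methyl-3-oxocyclohexyl]-6-methylhepta-1,5-dien-3-yl (2Z)-2-methylbut-2-enoate | C=C([C@H](CC=C(C)C)OC(=O)/C(C)=C\C)[C@@H]1CC[C@](C)(O)C(=O)[C@H]1O[Si](C)(C)C(C)(C)C
F5 | step 12 | (3S)-2-[(1S,6S)-6-[(TBS)oxy]-4-methyl-5-oxocyclohex-3-en-1-yl]-6-methylhepta-1,5-dien-3-yl (2Z)-2-methylbut-2-enoate | C=C([C@H](CC=C(C)C)OC(=O)/C(C)=C\C)[C@@H]1CC=C(C)C(=O)[C@H]1O[Si](C)(C)C(C)(C)C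
F6 | step 12 | (3S)-2-[(1S,5S,6S)-6-[(TBS)oxy]-5-hydroxy-4-methylcyclohex-3-en-1-yl]-6-methylhepta-1,5-dien-3-yl (2Z)-2-methylbut-2-enoate | C=C([C@H](CC=C(C)C)OC(=O)/C(C)=C\C)[C@@H]1CC=C(C)[C@H](O)[C@H]1O[Si](C)(C)C(C)(C)C
F7 | step 12 | (3S)-2-[(1R,2R,3S,4S,6S)-3-[(TBS)oxy]-2-hydroxy-1-methyl-7-oxabicyclo[4.1.0]heptan-4-yl]-6-methylhepta-1,5-dien-3-yl (2Z)-2-methylbut-2-enoate | C=C([C@H](CC=C(C)C)OC(=O)/C(C)=C\C)[C@@H]1C[C@@H]2O[C@]2(C)[C@H](O)[C@H]1O[Si](C)(C)C(C)(C)C
F8 | step 5 | (6S)-1,1-dimethoxy-9-methyl-5-oxodec-8-en-6-yl benzoate | COC(OC)CCCC(=O)[C@@H](OC(=O)c1ccccc1)CC=C(C)C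
F9 | step 5 | (2S,3R,5S)-1-[(TBS)oxy]-3-(3,3-dimethoxypropyl)-2-hydroxy-8-methyl-4-oxonon-7-en-5-yl benzoate | CC(C)=CC[C@H](OC(=O)c1ccccc1)C(=O)[C@H](CCC(OC)OC)[C@H](O)CO[Si](C)(C)C(C)(C)C
F10 | step 5 | (2S,3R,5S)-1,2-bis[(TBS)oxy]-3-(3,3-dimethoxypropyl)-8-methyl-4-oxonon-7-en-5-yl benzoate | CC(C)=CC[C@H](OC(=O)c1ccccc1)C(=O)[C@H](CCC(OC)OC)[C@H](O[Si](C)(C)C(C)(C)C)CO[Si](C)(C)C(C)(C)C
F11 | step 5 | (2S,3S,5S)-1,2-bis[(TBS)oxy]-3-(3,3-dimethoxypropyl)-8-methyl-4-methylidenenon-7-en-5-yl benzoate | CC(C)=CC[C@H](OC(=O)c1ccccc1)C(=C)[C@H](CCC(OC)OC)[C@H](O[Si](C)(C)C(C)(C)C)CO[Si](C)(C)C(C)(C)C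
F12 | step 5 | (2S,3S,5S)-1,2-bis[(TBS)oxy]-3-(3,3-dimethoxypropyl)-8-methyl-4-methylidenenon-7-en-5-ol | CC(C)=CC[C@H](O)C(=C)[C@H](CCC(OC)OC)[C@H](O[Si](C)(C)C(C)(C)C)CO[Si](C)(C)C(C)(C)C
F13 | step 14 | (1S,3S,4S,6S)-1-methyl-4-[(3S)-6-methyl-3-{[(2Z)-2-methylbut-2-enoyl]oxy}hepta-1,5-dien-2-yl]-2-oxo-7-oxabicyclo[4.1.0]heptan-3-yl 2-[bis(2,2,2-trifluoroethoxy)phosphoryl]propanoate (phosphonate carbon epimers) | C=C([C@H](CC=C(C)C)OC(=O)/C(C)=C\C)[C@@H]1C[C@@H]2O[C@]2(C)C(=O)[C@H]1OC(=O)C(C)P(=O)(OCC(F)(F)F)OCC(F)(F)F
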